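The earlier runs and the new flask were computed for an exercise; scatter was added.

The choice at hand is how much substrate to charge against a fixed 57.2 mM of coupling partner, judged by the yield of target after 5.0 h.

common to all: coupling partner 57.2 mM; free catalyst 0.70 mM
- dusk: substrate 13 mM; run made earlier
- winter: substrate 250 mM; run made earlier
- south: substrate 20 mM; time 5.0 h
- west: substrate 40 mM; time 5.0 h
- east: substrate 80 mM; time 5.0 h
- south-west: substrate 200 mM; time 5.0 h
- north: substrate 400 mM; time 5.0 h

- dusk (time / h: target / %, substrate / %): 0.167: 4.2, 83.2; 0.500: 16.6, 64.8; 0.833: 24.5, 55.9; 1.33: 32.8, 49.6; 2.00: 37.8, 44.6; 2.50: 39.7, 45.2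
- winter (time / h: target / %, substrate / %): 0.200: 2.9, 84.2; 0.333: 6.5, 77.3; 0.500: 11.1, 71.1; 0.833: 14.7, 64.4; 1.50: 20.4, 54.3; 2.50: 22.6, 46.9

(each reading ± 0.5 percentage points)

- steps under discussion: free catalyst + open intermediate <-> catalyst intermediate; substrate + free catalyst <-> free catalyst + open intermediate; coupling partner + catalyst intermediate -> free catalyst + target; coupling partner + free catalyst -> spent catalyst
- "hardly changes" means that all values lie within two and a half points (for a concentration: within two and a half percent of the largest)

1. amount of target at the end, in percent of the substrate charged for south, west, east, south-west, north, in this order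
2. the shape of the row from first to last (rises, then falls / falls, then rises / rises all the way / hardly changes / falls all the way)

In the steps under discussion, substrate opens reversibly on free catalyst, and open intermediate binds free catalyst reversibly as catalyst intermediate. Coupling partner then turns catalyst intermediate into target and free catalyst, but it also turns free catalyst into spent catalyst. One target therefore costs one coupling partner. Call partner ceiling the yield reached when each partner charged has become a target, that is, c(coupling partner) over c(substrate) as charged; for south-west it is 28.6 %. Equal charges are the reference point of this scale, with a ceiling of 100 %.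

Winter tests it:

ceiling = 57.2 mM / 250 mM = 22.9 %
reading at 2.50 h = 22.6 %

The gap of 0.30 percentage points is smaller than the scatter of 0.5 points, so this winter reading lies within the scatter of its ceiling. Coupling partner is the limiting reagent of winter, with a charge smaller than that of substrate.

Dusk is the other case. Its target levels off near 39.7 %, which accounts for 9.02 % of the partner charged, while its substrate stays near 45.2 %. Something other than the partner stops dusk, and spent catalyst is the step on the list that fits.

What would have to be true for the row not to fall at its end? North's ceiling would have to reach that dusk plateau, yet it is lower: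

north: 57.2 mM / 400 mM = 14.3 %, below 39.7 %

East's ceiling of 71.5 % stands above the plateau, and south-west's below it. This reckoning puts south, west and east near the plateau, and south-west and north on their ceilings.

The forecast, higher at east, reads 42 %, 45 %, 51 %, 28.2 % and 14.2 %, shape rises, then falls, and in its words “partner caps the target”.

The flasks give 41.6 %, 43.8 %, 47.5 %, 28.4 % and 14.2 %, shape rises, then falls.

    free catalyst + open intermediate ⇌ catalyst intermediate (K = 33.0 M⁻¹, k = 140 M⁻¹ min⁻¹)
    substrate + free catalyst ⇌ free catalyst + open intermediate (K = 1.40, k = 32.0 M⁻¹ min⁻¹)
    coupling partner + catalyst intermediate → free catalyst + target (k = 100 M⁻¹ min⁻¹)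
    coupling partner + free catalyst → spent catalyst (k = 0.390 M⁻¹ min⁻¹)

The row turns at 86 mM of substrate, at a yield of 47.7 %. South-west, after 5.00 h, keeps 0.19 % of its coupling partner beside 36.0 % of substrate and 35.5 % of open intermediate, and its 28.4 % lies 0.2 points under its ceiling of 28.6 %. North has a ceiling of 14.3 %, gives 14.2 %, and keeps 0 % of its coupling partner.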